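The second reagent is wanted by two steps, and the next run hangs on how much of it survives the substrate: we must decide whether to leave the flask longer or to charge it differently.

    second reagent + intermediate → target (k1 = 0.68 L mol⁻¹ s⁻¹)
    substrate + partner → intermediate (k2 = 0.21 L mol⁻¹ s⁻¹)
    substrate + second reagent → side product (k3 = 5.5 L mol⁻¹ s⁻¹)
    target → over-reaction product (k4 = 4.6 × 10⁻⁶ s⁻¹)

substrate 10 mM; partner 50.0 mM; second reagent 6.00 mM; time 30 min

1. amount of target at 30 min, in percent of the substrate charged
2. amount of target if the flask were left three thousand times as long, in percent of the substrate charged

Our own reckoning starts from the crossover level, the amount of second reagent at which substrate goes equally fast down both of its paths, with the partner held at its charge: 1.91 mM, the partner charge divided by the selectivity factor of 26.2. This flask starts at 6.00 mM, which is 3.14 times the crossover level. Dividing the two rate laws and integrating gives R, the second reagent left when substrate is gone: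

ln(charge/R) = (substrate charge − reagent charge + R)/crossover level.

Ignoring target made during the race, this gives 0.554 mM. That amount meets the 4.55 mM of intermediate reckoned by the same balance, one for one, and with intermediate held there the second reagent has a half-life of 3.73 min, shorter than the run of 30 min, so we commit to 5.54% target. Target's lifetime of 60.4 h is far shorter than the long wait of 1500 h, which is 24.8 lifetimes, so waiting loses target. The crossover level stands below the charged second reagent, and with the constants fixed it grows in step with the partner charge, so our next run would raise the partner rather than wait.

The forecast gave 7% and <0.001%. It held the second reagent to be “mostly consumed by the fast reaction with substrate before intermediate builds up”, and its target stands above ours.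

The flask gives 6.54% and 0%. At the start of this flask, the side path used substrate 3.1 times as fast as the partner path. At 30.0 min this flask holds 53.4% side product, 40.0% intermediate and 6.54% target.

In the neighbour with 200 mM of partner, the crossover level becomes 7.64 mM, above the charged second reagent, and the same equation leaves 2.54 mM, so 25.4% target. That flask gives 25.6%, with 34.1% side product.

(The constants used here were drawn at random within sensible limits; no experiment stands behind them.)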